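**Retrosynthetic overview**
- Target ← ferutinin by face-selective epoxidation; ferutinin ← diol 11 + 4-iodophenol + CO by palladium-catalysed carbonylative esterification of the secondary hydroxyl.
- Diol 11 ← seven-membered ring by ring-closing metathesis of a 2,3-trans cyclopentane diene-diol; tertiary carbinol by isopropyl addition to a cyclopentanone.
- Cyclopentanone ← key step: stereospecific semipinacol ring expansion of a 2,3-epoxy cyclobutanol, in which the quaternary ring carbon migrates, the ring-fusion CH is set and the carbinol oxygen is carried along.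
- Epoxy cyclobutanol ← (R)-2-allyl-2-methylcyclobutanone + 2-methylpent-1-en-4-yne, then catalyst-controlled epoxidation of the (E)-alkene.
- Quaternary centre ← new direct enantioselective α-allylation of 2-methylcyclobutanone. Ring order: four-membered (bought) → five-membered (ring expansion) → seven-membered (metathesis).

Assumption: 2-methylpent-1-en-4-yne and the L-series Shi ketone are taken as purchasable; 2-methylcyclobutanone is used as the racemate.

**Step 1**
Reactants: 1 2-methylcyclobutan-1-one (racemic); 2 prop-2-en-1-ol (allyl alcohol)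
Product: 3 (R)-2-allyl-2-methylcyclobutan-1-one
Conditions: Pd(PPh3)4 (3 mol %), 3,3'-bis(2,4,6-triisopropylphenyl)-1,1'-binaphthyl-2,2'-diyl hydrogen phosphate [TRIP, 6 mol %; used as whichever enantiomer proves to deliver (R)-3], Ph2CHNH2 (40 mol %), MTBE, 5 Å MS, 40 °C; then 1 M HCl
Reagents that add atoms: none
Why: Proposed new method: benzhydrylamine condenses with racemic 1 to the more substituted enamine (the old stereocentre becomes sp2, so both enantiomers converge), Pd(PPh3)4 and the acid ionise allyl alcohol to a cationic π-allyl complex, and the chiral phosphate, hydrogen-bonded to the enamine N–H and ion-paired with the π-allyl cation, directs C–C bond formation to one face to set the (R) quaternary centre before hydrolysis releases the amine; the closest known reactions are the amine/chiral phosphoric acid/palladium α-allylation of α-branched aldehydes with allylic alcohols and the palladium-catalysed decarboxylative allylic alkylation (Tsuji–Trost type) that gives α-quaternary cyclobutanones.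

**Step 2**
Reactants: 3 (R)-2-allyl-2-methylcyclobutan-1-one; 4 2-methylpent-1-en-4-yne
Product: 6 (2R)-2-allyl-2-methyl-1-[(1E)-4-methylpenta-1,4-dien-1-yl]cyclobutan-1-ol (both carbinol epimers), via propargylic alkoxide 5 (not isolated)
Conditions: 4, n-BuLi, THF, −78 °C; add 3; then NaAlH2(OCH2CH2OMe)2, −78 °C → rt; aq. NH4Cl
Reagents that add atoms: none
Why: Acetylide 1,2-addition to the strained ketone followed by alkoxide-directed trans-hydroalumination of the propargylic alkoxide gives only the (E)-alkene, and the new carbinol centre may form as a mixture because it becomes the carbonyl carbon in step 4.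

**Step 3**
Reactants: 6 (2R)-2-allyl-2-methyl-1-[(1E)-4-methylpenta-1,4-dien-1-yl]cyclobutan-1-ol
Product: 7 (2R)-2-allyl-2-methyl-1-[(2R,3S)-3-(2-methylprop-2-en-1-yl)oxiran-2-yl]cyclobutan-1-ol
Conditions: L-series Shi ketone (1,2:4,5-di-O-isopropylidene-β-L-erythro-2,3-hexodiulo-2,6-pyranose, 30 mol %), KHSO5 (as 2KHSO5·KHSO4·K2SO4), K2CO3, Bu4NHSO4, MeCN/CH2(OMe)2/aq. Na2B4O7 buffer (pH 10.5), 0 °C
Reagents that add atoms: potassium peroxymonosulfate, [K+].[O-]S(=O)(=O)OO
Why: Shi asymmetric epoxidation, in which the chiral dioxirane reacts fastest with the trans-disubstituted alkene (the 1,1-disubstituted and monosubstituted alkenes are slow) and, under catalyst control through the spiro transition state, gives the (2R,3S)-epoxide whatever the carbinol configuration, fixing the two carbons that become the ring-fusion CH and the secondary carbinol.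

**Step 4**
Reactants: 7 (2R)-2-allyl-2-methyl-1-[(2R,3S)-3-(2-methylprop-2-en-1-yl)oxiran-2-yl]cyclobutan-1-ol
Product: 8 (2S,3R)-3-allyl-2-[(1S)-1-hydroxy-3-methylbut-3-en-1-yl]-3-methylcyclopentan-1-one
Conditions: BF3·OEt2 (20 mol %), CH2Cl2, −78 → −30 °C; Et3N quench
Reagents that add atoms: none
Why: Semipinacol rearrangement of a 2,3-epoxy alcohol with ring expansion driven by release of cyclobutane strain, in which the more substituted (quaternary) ring carbon migrates antiperiplanar to the breaking C–O bond with inversion at the epoxide carbon and retention in the migrating carbon, so the ring-fusion hydrogen is set cis to the allyl arm, the secondary carbinol keeps its configuration and both carbinol epimers of 7 give the same ketone.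

**Step 5**
Reactants: 8 (2S,3R)-3-allyl-2-[(1S)-1-hydroxy-3-methylbut-3-en-1-yl]-3-methylcyclopentan-1-one; 9 isopropylmagnesium chloride
Product: 10 (1R,2S,3R)-3-allyl-2-[(1S)-1-hydroxy-3-methylbut-3-en-1-yl]-3-methyl-1-(propan-2-yl)cyclopentan-1-ol
Conditions: 9 (3 equiv), CeCl3 (3 equiv), THF, −78 → 0 °C; aq. NH4Cl
Reagents that add atoms: none
Why: Cerium-mediated Grignard 1,2-addition (which suppresses enolisation and β-hydride reduction) takes place on the ketone face anti to the adjacent side chain, placing the new hydroxyl cis to that side chain and to the methyl group, i.e. (1R).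

**Step 6**
Reactants: 10 (1R,2S,3R)-3-allyl-2-[(1S)-1-hydroxy-3-methylbut-3-en-1-yl]-3-methyl-1-(propan-2-yl)cyclopentan-1-ol
Product: 11 (3R,3aS,4S,8aR)-6,8a-dimethyl-3-(propan-2-yl)-1,2,3,3a,4,5,8,8a-octahydroazulene-3,4-diol
Conditions: second-generation Grubbs catalyst (5 mol %), CH2Cl2 (5 mM), 40 °C
Reagents that add atoms: none
Why: Ring-closing metathesis between the allyl and 2-methylallyl arms, held trans on the cyclopentane, closes the trans-fused seven-membered ring with its trisubstituted alkene and releases ethene without touching any stereocentre.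

**Step 7**
Reactants: 12 4-iodophenol
Product: 13 tert-butyl(4-iodophenoxy)dimethylsilane
Conditions: t-BuMe2SiCl, imidazole, DMF, 23 °C
Reagents that add atoms: tert-butyldimethylsilyl chloride, CC(C)(C)[Si](C)(C)Cl
Why: Standard silylation masks the phenol so that it cannot compete as a nucleophile in the carbonylation.

**Step 8**
Reactants: 11 (3R,3aS,4S,8aR)-6,8a-dimethyl-3-(propan-2-yl)-1,2,3,3a,4,5,8,8a-octahydroazulene-3,4-diol; 13 tert-butyl(4-iodophenoxy)dimethylsilane; 14 carbon monoxide
Product: 16 ferutinin, via silyl-protected ferutinin 15 (not isolated)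
Conditions: Pd(OAc)2 (5 mol %), Xantphos (6 mol %), CO (1 atm), Et3N, toluene, 90 °C; then Bu4NF, AcOH, THF, 0 °C (same flask)
Reagents that add atoms: none
Why: Palladium-catalysed alkoxycarbonylation (oxidative addition of the aryl iodide to zerovalent palladium, CO insertion, alcoholysis of the acyl–palladium) esterifies the secondary hydroxyl while the tertiary one is too hindered, and buffered fluoride then removes the aryl silyl ether without touching the ester or any stereocentre.

**Step 9**
Reactants: 16 ferutinin
Product: 17 target
Conditions: mCPBA (1.1 equiv), NaHCO3, CH2Cl2, 0 °C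
Reagents that add atoms: meta-chloroperoxybenzoic acid, OOC(=O)c1cccc(Cl)c1
Why: Prilezhaev epoxidation of the only alkene, where the peracid is expected to approach from the face opposite the angular methyl group that shields the other face of the seven-membered ring, giving the epoxide cis to the ring-fusion hydrogen as in the target.

**Compound list**
1 | 2-methylcyclobutan-1-one (racemic) | CC1CCC1=O | starting material
2 | prop-2-en-1-ol (allyl alcohol) | C=CCO | starting material
3 | (R)-2-allyl-2-methylcyclobutan-1-one | C=CC[C@@]1(C)CCC1=O | intermediate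
4 | 2-methylpent-1-en-4-yne | CC(=C)CC#C | starting material
5 | (2R)-2-allyl-2-methyl-1-(4-methylpent-4-en-1-yn-1-yl)cyclobutan-1-ol, present as its lithium alkoxide (both carbinol epimers) | C=CC[C@@]1(C)CCC1(O)C#CCC(C)=C | intermediate
6 | (2R)-2-allyl-2-methyl-1-[(1E)-4-methylpenta-1,4-dien-1-yl]cyclobutan-1-ol (both carbinol epimers) | C=CC[C@@]1(C)CCC1(O)/C=C/CC(C)=C | intermediate
7 | (2R)-2-allyl-2-methyl-1-[(2R,3S)-3-(2-methylprop-2-en-1-yl)oxiran-2-yl]cyclobutan-1-ol (both carbinol epimers) | C=CC[C@@]1(C)CCC1(O)[C@@H]2O[C@H]2CC(C)=C | intermediate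
8 | (2S,3R)-3-allyl-2-[(1S)-1-hydroxy-3-methylbut-3-en-1-yl]-3-methylcyclopentan-1-one | O=C1CC[C@](C)(CC=C)[C@H]1[C@@H](O)CC(C)=C | intermediate
9 | isopropylmagnesium chloride | CC(C)[Mg]Cl | starting material
10 | (1R,2S,3R)-3-allyl-2-[(1S)-1-hydroxy-3-methylbut-3-en-1-yl]-3-methyl-1-(propan-2-yl)cyclopentan-1-ol | CC(C)[C@]1(O)CC[C@](C)(CC=C)[C@H]1[C@@H](O)CC(C)=C | intermediate
11 | (3R,3aS,4S,8aR)-6,8a-dimethyl-3-(propan-2-yl)-1,2,3,3a,4,5,8,8a-octahydroazulene-3,4-diol | CC(C)[C@]1(O)CC[C@]2(C)CC=C(C)C[C@H](O)[C@H]21 | intermediate
12 | 4-iodophenol | Oc1ccc(I)cc1 | starting material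
13 | tert-butyl(4-iodophenoxy)dimethylsilane | CC(C)(C)[Si](C)(C)Oc1ccc(I)cc1 | intermediate
14 | carbon monoxide | [C-]#[O+] | starting material
15 | ferutinin tert-butyldimethylsilyl ether (silyl on the phenol oxygen) | CC(C)[C@]1(O)CC[C@]2(C)CC=C(C)C[C@H](OC(=O)c3ccc(O[Si](C)(C)C(C)(C)C)cc3)[C@H]21 | intermediate
16 | ferutinin (4-hydroxybenzoate of diol 11 at the secondary hydroxyl) | CC(C)[C@]1(O)CC[C@]2(C)CC=C(C)C[C@H](OC(=O)c3ccc(O)cc3)[C@H]21 | intermediate
17 | target | CC(C)[C@]1(O)CC[C@]2(C)C[C@@H]3O[C@]3(C)C[C@H](OC(=O)c3ccc(O)cc3)[C@H]21 | target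

**Step count and risks**
Total: 9 steps. Longest linear sequence: 8 steps (steps 1–6, 8, 9); step 7 is a one-step side branch.

Step 1 (the proposed new allylation). Risks are allylation at the less substituted α-carbon, double allylation and low enantioselectivity. The fallback uses known chemistry and sets out from 1: the thermodynamic silyl enol ether trimethyl[(2-methylcyclobut-1-en-1-yl)oxy]silane F1 is made with Me3SiCl, NaI and Et3N in MeCN. It is then allylated enantioselectively (Tsuji allylation of an enol silane) with allyl methyl carbonate, Pd2(dba)3, (R)-t-Bu-PHOX and Bu4N[Ph3SiF2] in THF, which returns to 3.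

Step 3 (Shi epoxidation). Risks are competing epoxidation of the 2-methylallyl alkene and incomplete catalyst control next to the bulky carbinol. The fallback sets out from 3 and takes the epoxide configuration from the chiral pool. (S)-Epichlorohydrin is opened with isopropenylmagnesium bromide (CuI cat.) to the chlorohydrin (S)-1-chloro-4-methylpent-4-en-2-ol F2, which NaOH closes to (S)-2-(2-methylprop-2-en-1-yl)oxirane F3. Trans-selective α-lithiation of F3 (s-BuLi, a diamine ligand, Et2O, −90 °C) and addition to ketone 3 gives epoxy alcohol 7 directly.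

Step 5 (isopropyl addition). Risks are enolisation, β-hydride reduction and retro-aldol cleavage of the β-alkoxy ketone. The fallback sets out from 8 and reverses the order of ring closure and addition. Ring-closing metathesis with the second-generation Grubbs catalyst first gives the trans-fused hydroxy ketone (3aS,4S,8aR)-4-hydroxy-6,8a-dimethyl-2,3a,4,5,8,8a-hexahydroazulen-3(1H)-one F4. Addition of i-PrLi/CeCl3 to this rigid bicyclic ketone, from the face opposite the angular methyl, then arrives at 11.

**Further compounds**
F1 | step 1 | trimethyl[(2-methylcyclobut-1-en-1-yl)oxy]silane | CC1=C(O[Si](C)(C)C)CC1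
F2 | step 3 | (S)-1-chloro-4-methylpent-4-en-2-ol | ClC[C@@H](O)CC(C)=C
F3 | step 3 | (S)-2-(2-methylprop-2-en-1-yl)oxirane | C1O[C@H]1CC(C)=C
F4 | step 5 | (3aS,4S,8aR)-4-hydroxy-6,8a-dimethyl-2,3a,4,5,8,8a-hexahydroazulen-3(1H)-one | O=C1CC[C@]2(C)CC=C(C)C[C@H](O)[C@H]21
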